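## The problem

The target 16 is a chain of five benzene rings joined only through four diaryl ether oxygens and carrying thirteen free hydroxyls. Lettered A to E from the 2,4,6-trihydroxyphenyl end, ring A is a phloroglucinol unit, ring B a 3,5-dihydroxy-1,4-dioxygenated ring, ring C a pentaoxygenated ring, ring D a 3,4-dihydroxy-1,5-dioxygenated ring and ring E a 3,4,5-trihydroxyphenyl cap. There are no stereocentres and no carbon–carbon bonds between rings, so the problem is purely one of regiochemistry: which oxygen of each polyhydroxylated ring becomes an ether and which stays free. Three of the four ether oxygens sit on carbons flanked on both sides by oxygen substituents (ring A C1, ring B C4, ring C C2), the positions where copper-mediated etherification is slowest. Ring C is the centre of the difficulty. Numbered C1 (ether to ring B), C2 (ether to ring D), C3 to C5 (hydroxyls) and C6 (its only hydrogen), it bears five contiguous oxygens, two of them adjacent aryl ethers. The free polyphenol, with pyrogallol motifs in rings C and E, is oxidised by air once deprotonated, so the hydroxyls must stay masked through all bond-forming steps and the final unmasking must use neither base nor oxidant. The enabling feature is that the C4 and C5 hydroxyls of ring C form a catechol whose ortho-quinone has exactly C1 and C2 as its two β-carbons (C1 is β to the C5 carbonyl, C2 to the C4 carbonyl). The C3 oxygen, carried as a methyl ether, makes these two β-carbons electronically different.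

## Retrosynthesis

**16 from 15.** The last cut removes eleven O-methyl groups from 15, which already has the ring C catechol free. Methyl is chosen over benzyl because every monomer is sold as its methyl ether and because aryl methyl ethers are inert to the anode, to phosphate base with copper at 90 °C, and to peracid. The forward reaction must cleave eleven alkyl–oxygen bonds by a Lewis acid and leave the four aryl–oxygen–aryl bonds intact, without base or oxidant.

**15 from 11, 5 and 10.** The two aryl C–O bonds at ring C C1 and C2 are cut together. Ring C becomes commercial 3-methoxycatechol 11, and the 41-carbon product falls into a seven-carbon unit and two isomeric 17-carbon phenols, 5 (rings A–B) and 10 (rings D–E). The neighbouring cut, making the same two bonds one at a time by copper coupling on a ring C dihalide, needs a purpose-built ring C block and a second coupling at a carbon flanked on both sides. Cutting the A–B or D–E ether last would leave the ring C problem inside a larger fragment. In the forward direction, anodic oxidation of 11 gives quinone 12. Phenol 5 must add through oxygen at the β-carbon remote from the methoxy group to give catechol 13. Reoxidation to quinone 14 and addition of phenol 10 at the remaining β-carbon then gives 15. The reaction must oxidise the catechol and not the phenols, and must direct the second phenol to C2 of ring C and not to exchange at C1.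

**5 from 3 from 1 and 2.** The free hydroxyl of 5 (ring B C4) is traced back to the formyl group of aldehyde 3 through a Baeyer–Villiger oxidation that passes through formate 4. The ring A–O–ring B bond of 3 is then cut to commercial 2,4,6-trimethoxyphenol 1 and 4-bromo-2,6-dimethoxybenzaldehyde 2. The cut is placed so that the doubly ortho-substituted partner is the nucleophile, and the bromide of 2 is unhindered and activated by the para formyl group. The opposite polarity would put both ortho substituents on the halide, where copper insertion suffers. The formyl group serves twice, as activator and as latent phenol oxygen, so no protecting-group step is needed.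

**10 from 8 from 6 and 7.** The same logic gives phenol 10 from aldehyde 8 through formate 9, and 8 from commercial 3,4,5-trimethoxyphenol 6 and 3-bromo-4,5-dimethoxybenzaldehyde 7. Here the phenol is unhindered and the bromide has a single ortho methoxy group, the classical partner type for Ullmann ether synthesis.

## Roads not taken

**Alternative 1:** ring A would be built rather than bought.
- Cut and key step: two C–C bonds of ring A are formed by an alkoxide-mediated double Claisen condensation. The two methylene carbons of dimethyl 3-oxopentanedioate A1 attack the two ester carbonyls of aryloxymalonate A2 (aryl = ring B with its C4 oxygen as a benzyl ether). Enolisation gives phloroglucinol diester A3.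
- Merits: the ring A–ring B ether is made beforehand by substitution at a malonate carbon, so no doubly ortho-substituted phenol has to be coupled. The 2,4,6-oxygenation of ring A is fixed by construction.
- Weak points: the methine of A2 is the most acidic site in the flask, and its enolate is a poor acceptor. A3 carries two esters that must be saponified and decarboxylated, and three free hydroxyls that must then be capped. Ring C is left untouched.
- Comparison: this road is better in avoiding a hindered C–O coupling. Against that, the chosen plan reaches 5 in two steps, with the hindered phenol 1 as nucleophile against an activated bromide, where this road needs at least five. All the effort of Alternative 1 goes into the one ether that is easiest to buy into.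

**Alternative 2:** ring C would be built from a four-membered ring.
- Cut and key step: thermolysis of the 4-[(Z)-2-aryloxyvinyl]-2,3,4-trimethoxycyclobutenone A4 (aryl = the ring A–B unit) opens the ring to a dienylketene. Its 6π closure forms the ring C C1–C2 bond and, after tautomerisation, gives phenol A5 with its only free hydroxyl at ring C C2.
- Merits: the pentaoxygenated ring arises with an unambiguous substitution pattern, and the oxygen that must carry ring D is the one left free. This is a regiochemical guarantee that the chosen plan does not have, since it relies on the electronic bias of a quinone.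
- Weak points: A4 needs a (Z)-2-aryloxyvinyl metal reagent bearing the bulky ring A–B aryloxy group, which can lose aryloxide by elimination. It also needs addition to a squaric ester and O-methylation of a tertiary alkoxide. After the ring expansion, the C2–O–ring D bond still has to be made by copper coupling of a phenol flanked by aryloxy and methoxy groups, the hardest coupling of the molecule.
- Comparison: this road is safer in regiochemistry but several steps longer and linear. The chosen plan sets against it two C–O bonds in one operation, no metal or halogen on ring C, and convergence from two equal halves.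

**Alternative 3:** ring B would be built between rings A and C.
- Cut and key step: heating the 4-aryloxy-3-ethoxycyclobutenone A6 (aryl = ring C with its C2 oxygen as a benzyl ether) with the ring A aryl ethynyl ether A7 starts a Danheiser benzannulation. The sequence is four-electron ring opening, [2+2] addition of the vinylketene to the alkyne, a second ring opening and 6π closure. It gives phenol A8, in which ring B carries both of its aryl ethers.
- Merits: two of the four ether links are in place without any coupling of a hindered phenol. The union is convergent and regiospecific, and the ring C C2 oxygen is differentiated as a benzyl ether.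
- Weak points: A6 and A7 each need several steps, and the ynol ether of a doubly ortho-substituted phenol is thermally fragile. After debenzylation, the ring C–ring D ether still requires the same hindered copper coupling as in Alternative 2.
- Comparison: this road is equal or better in certainty of regiochemistry at ring B. Against that, the chosen plan has a six-step total and its ring C ethers need no hindered coupling, at the price of one unproven step.

Key step: step 5

Assumption: aldehydes 2 and 7 are taken as purchased catalogue compounds; 7 is otherwise one O-methylation away from 5-bromovanillin.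

## Route

Step 1
Reactants: 1 2,4,6-trimethoxyphenol; 2 4-bromo-2,6-dimethoxybenzaldehyde
Product: 3 2,6-dimethoxy-4-(2,4,6-trimethoxyphenoxy)benzaldehyde
Conditions: CuI (10 mol %), picolinic acid (20 mol %), K3PO4, DMSO, 90 °C, Ar
Reagents that add atoms: none
Why: Ullmann-type C–O coupling under ligand-accelerated catalysis by monovalent copper, a system suited to ortho,ortho-disubstituted phenols. The bromide of 2 has no ortho substituent and is activated by the para formyl group, which has no enolisable hydrogen and should survive the phosphate base.

Step 2
Reactants: 3 2,6-dimethoxy-4-(2,4,6-trimethoxyphenoxy)benzaldehyde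
Product: 5 2,6-dimethoxy-4-(2,4,6-trimethoxyphenoxy)phenol, via aryl formate 4 (not isolated)
Conditions: mCPBA, CH2Cl2, 0 °C to rt; then K2CO3 (cat.), MeOH, rt
Reagents that add atoms: 3-chloroperoxybenzoic acid (mCPBA), OOC(=O)c1cccc(Cl)c1
Why: Baeyer–Villiger (Dakin-type) oxidation; the electron-rich aryl group migrates in the Criegee adduct to give formate 4, which is cleaved by base-catalysed methanolysis. The oxidisable phenol stays masked as its formate while peracid is present and is released only after the peracid has been washed out.

Step 3
Reactants: 6 3,4,5-trimethoxyphenol; 7 3-bromo-4,5-dimethoxybenzaldehyde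
Product: 8 3,4-dimethoxy-5-(3,4,5-trimethoxyphenoxy)benzaldehyde
Conditions: CuI (10 mol %), picolinic acid (20 mol %), K3PO4, DMSO, 90 °C, Ar
Reagents that add atoms: none
Why: Ullmann ether synthesis between an unhindered, electron-rich phenol and a bromide with a single ortho methoxy group, the classical bromoveratraldehyde-type partner for diaryl ethers.

Step 4
Reactants: 8 3,4-dimethoxy-5-(3,4,5-trimethoxyphenoxy)benzaldehyde
Product: 10 3,4-dimethoxy-5-(3,4,5-trimethoxyphenoxy)phenol, via aryl formate 9 (not isolated)
Conditions: mCPBA, CH2Cl2, 0 °C to rt; then K2CO3 (cat.), MeOH, rt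
Reagents that add atoms: 3-chloroperoxybenzoic acid (mCPBA), OOC(=O)c1cccc(Cl)c1
Why: Baeyer–Villiger oxidation with aryl migration favoured by the para methoxy group, as in the standard conversion of alkoxybenzaldehydes into alkoxyphenols, followed by methanolysis of formate 9.

Step 5
Reactants: 11 3-methoxycatechol; 5 2,6-dimethoxy-4-(2,4,6-trimethoxyphenoxy)phenol; 10 3,4-dimethoxy-5-(3,4,5-trimethoxyphenoxy)phenol
Product: 15 5-[2,6-dimethoxy-4-(2,4,6-trimethoxyphenoxy)phenoxy]-4-[3,4-dimethoxy-5-(3,4,5-trimethoxyphenoxy)phenoxy]-3-methoxybenzene-1,2-diol, via 3-methoxy-1,2-benzoquinone 12 (not isolated), via monoether catechol 13 (not isolated), via monoether quinone 14 (not isolated)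
Conditions: graphite felt anode, Pt cathode, divided cell, controlled potential (first anodic wave of 11), LiClO4, 2,6-lutidine, MeCN, 0 °C, Ar; 5 (1.0 equiv), 2 F/mol; then 10 (1.5 equiv), 2 F/mol
Reagents that add atoms: none
Why: Proposed new method: at the anode, held at the foot of the first oxidation wave of 11, the catechol loses two electrons and two protons (taken up by 2,6-lutidine) to give quinone 12, and the lutidine-bound phenol 5 adds through oxygen in 1,4 fashion to C5 of 12 (the later ring C C1), after which tautomerisation gives catechol 13. Catechol 13 is oxidised at the same potential, or by 12 in solution, to quinone 14, and phenol 10, added only when 5 has been consumed, attacks the remaining β-carbon C4 (ring C C2); aromatisation gives 15, so the whole is an ECEC sequence that passes 4 F/mol and releases hydrogen at the cathode. The closest known reaction type is the anodic oxidation of catechols with in situ Michael trapping of the ortho-quinone by methanol, thiols, amines or sulfinates, which gives 4,5-disubstituted catechols; phenolic oxygen nucleophiles and two different nucleophiles added in sequence to one catechol have not been shown. No ring is closed and no stereocentre is formed. The first selectivity needed is C5 over C4 in 12: the C3 methoxy group donates into C4 through its enol ether and leaves C5 as the more electrophilic β-carbon, the bias that is known to send other nucleophiles to C5 of this quinone. The second is addition at C4 of 14 in preference to exchange of the aryloxy group at C5 or of methoxide at C3: ipso attack is reversible and returns 14, whereas the C4 adduct aromatises irreversibly, and the two ortho methoxy groups of the ring B aryloxy substituent shield C5. Steric matching supports the order of events: phenol 5, whose ortho and para positions are all substituted and which can therefore react only through oxygen, meets the open C5 of 12 but should not add to the crowded C4 of 14, which is left for the unhindered phenol 10. Chemoselectivity of the oxidation rests on catechols being oxidised at lower potential than monophenols, on the methyl ethers being inert at that potential, and on the low stationary concentration of quinone, which disfavours quinone self-condensation.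

Step 6
Reactants: 15 5-[2,6-dimethoxy-4-(2,4,6-trimethoxyphenoxy)phenoxy]-4-[3,4-dimethoxy-5-(3,4,5-trimethoxyphenoxy)phenoxy]-3-methoxybenzene-1,2-diol
Product: 16 5-[2,6-dihydroxy-4-(2,4,6-trihydroxyphenoxy)phenoxy]-4-[3,4-dihydroxy-5-(3,4,5-trihydroxyphenoxy)phenoxy]benzene-1,2,3-triol
Conditions: BBr3 (excess), CH2Cl2, −78 °C to rt; then MeOH, 0 °C, evaporate; Ar
Reagents that add atoms: none
Why: Lewis-acid cleavage of aryl methyl ethers; BBr3 coordinates each methoxy oxygen and bromide removes the methyl group by SN2 attack. The diaryl ether bonds have no carbon open to such attack and should persist, and the conditions are free of base and oxidant.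

## Compound list

1 | 2,4,6-trimethoxyphenol | COc1cc(OC)c(O)c(OC)c1 | starting material
2 | 4-bromo-2,6-dimethoxybenzaldehyde | COc1cc(Br)cc(OC)c1C=O | starting material
3 | 2,6-dimethoxy-4-(2,4,6-trimethoxyphenoxy)benzaldehyde | COc1cc(OC)c(Oc2cc(OC)c(C=O)c(OC)c2)c(OC)c1 | intermediate
4 | 2,6-dimethoxy-4-(2,4,6-trimethoxyphenoxy)phenyl formate | COc1cc(OC)c(Oc2cc(OC)c(OC=O)c(OC)c2)c(OC)c1 | intermediate
5 | 2,6-dimethoxy-4-(2,4,6-trimethoxyphenoxy)phenol | COc1cc(OC)c(Oc2cc(OC)c(O)c(OC)c2)c(OC)c1 | intermediate
6 | 3,4,5-trimethoxyphenol | COc1cc(O)cc(OC)c1OC | starting material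
7 | 3-bromo-4,5-dimethoxybenzaldehyde | COc1cc(C=O)cc(Br)c1OC | starting material
8 | 3,4-dimethoxy-5-(3,4,5-trimethoxyphenoxy)benzaldehyde | O=Cc1cc(OC)c(OC)c(Oc2cc(OC)c(OC)c(OC)c2)c1 | intermediate
9 | 3,4-dimethoxy-5-(3,4,5-trimethoxyphenoxy)phenyl formate | O=COc1cc(OC)c(OC)c(Oc2cc(OC)c(OC)c(OC)c2)c1 | intermediate
10 | 3,4-dimethoxy-5-(3,4,5-trimethoxyphenoxy)phenol | Oc1cc(OC)c(OC)c(Oc2cc(OC)c(OC)c(OC)c2)c1 | intermediate
11 | 3-methoxycatechol (3-methoxybenzene-1,2-diol) | COc1cccc(O)c1O | starting material
12 | 3-methoxy-1,2-benzoquinone (3-methoxycyclohexa-3,5-diene-1,2-dione) | COC1=CC=CC(=O)C1=O | intermediate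
13 | 5-[2,6-dimethoxy-4-(2,4,6-trimethoxyphenoxy)phenoxy]-3-methoxybenzene-1,2-diol | COc1cc(Oc2c(OC)cc(Oc3c(OC)cc(OC)cc3OC)cc2OC)cc(O)c1O | intermediate
14 | 5-[2,6-dimethoxy-4-(2,4,6-trimethoxyphenoxy)phenoxy]-3-methoxycyclohexa-3,5-diene-1,2-dione | COC1=CC(Oc2c(OC)cc(Oc3c(OC)cc(OC)cc3OC)cc2OC)=CC(=O)C1=O | intermediate
15 | 5-[2,6-dimethoxy-4-(2,4,6-trimethoxyphenoxy)phenoxy]-4-[3,4-dimethoxy-5-(3,4,5-trimethoxyphenoxy)phenoxy]-3-methoxybenzene-1,2-diol | COc1cc(OC)c(Oc2cc(OC)c(Oc3cc(O)c(O)c(OC)c3Oc3cc(OC)c(OC)c(Oc4cc(OC)c(OC)c(OC)c4)c3)c(OC)c2)c(OC)c1 | intermediate
16 | 5-[2,6-dihydroxy-4-(2,4,6-trihydroxyphenoxy)phenoxy]-4-[3,4-dihydroxy-5-(3,4,5-trihydroxyphenoxy)phenoxy]benzene-1,2,3-triol | Oc1cc(O)c(Oc2cc(O)c(Oc3cc(O)c(O)c(O)c3Oc3cc(O)c(O)c(Oc4cc(O)c(O)c(O)c4)c3)c(O)c2)c(O)c1 | target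

## Step count and least certain steps

Total: 6 steps. Longest linear sequence: 4 steps (1, 2, 5, 6 or 3, 4, 5, 6).

**Step 5 (key step, proposed new method).**
- What may go wrong: the neutral phenols may add too slowly to the electrogenerated quinone, so that the quinone is lost to self-condensation. The second addition may be diverted to ipso substitution (aryloxy exchange at C5 or displacement of methoxide at C3), which scrambles the two aryloxy groups, or to attack through an ortho carbon of 10, which gives a biaryl. The electron-rich phenol 5 may itself be oxidised at the anode and lose ring A.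
- Fallback (known Ullmann chemistry; sets out from 10 and 5, returns at 16): commercial 5-bromo-1,2,3-trimethoxybenzene is iodinated with NIS and catalytic TFA in MeCN at one of its two equivalent free positions to give 1-bromo-2-iodo-3,4,5-trimethoxybenzene F1. Phenol 10 is coupled at the iodide, which reacts ahead of the bromide (CuI, picolinic acid, K3PO4, DMSO, 80 °C), to give 1-bromo-2-[3,4-dimethoxy-5-(3,4,5-trimethoxyphenoxy)phenoxy]-3,4,5-trimethoxybenzene F2. Phenol 5 is then coupled at the bromide with the same catalyst at 110 °C to give the tridecamethyl ether 1-[2,6-dimethoxy-4-(2,4,6-trimethoxyphenoxy)phenoxy]-2-[3,4-dimethoxy-5-(3,4,5-trimethoxyphenoxy)phenoxy]-3,4,5-trimethoxybenzene F3. Demethylation as in step 6 gives 16.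

**Step 1.**
- What may go wrong: C–O bond formation from the doubly ortho-substituted phenoxide may be slow, so that reductive loss of bromine from 2 or base-induced degradation of the aldehyde competes.
- Fallback (sets out from 1, returns at 3): metal-free nucleophilic aromatic substitution of 1 on commercial 4-fluoro-2,6-dimethoxybenzaldehyde (K2CO3, DMF, 120 °C). Fluoride para to the formyl group is displaced by addition–elimination, and no new compound is involved.

**Step 2.**
- What may go wrong: over-oxidation. The peracid may attack the highly activated ring A, or the released phenol may be oxidised to a quinone with loss of ring A.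
- Fallback (sets out from 1, returns at 5): commercial 4-bromo-2,6-dimethoxyphenol is benzylated (BnBr, K2CO3, DMF) to 2-(benzyloxy)-5-bromo-1,3-dimethoxybenzene F4. Ullmann coupling with 1 (catalyst of step 1, 110 °C) gives 2-[4-(benzyloxy)-3,5-dimethoxyphenoxy]-1,3,5-trimethoxybenzene F5. Hydrogenolysis (H2, Pd/C, EtOAc) frees 5 without any oxidant.

**Step 6.**
- What may go wrong: cleavage of the eleven methyl ethers may be incomplete, giving partially methylated polyphenols that are hard to separate. The free polyphenol may also be lost to air oxidation during chromatography.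
- Fallback (sets out from 15, returns at 16): after demethylation as in step 6, the crude polyphenol is peracetylated in the same flask (Ac2O, pyridine) to the tridecaacetate 5-[2,6-diacetoxy-4-(2,4,6-triacetoxyphenoxy)phenoxy]-4-[3,4-diacetoxy-5-(3,4,5-triacetoxyphenoxy)phenoxy]benzene-1,2,3-triyl triacetate F6. This is stable to air and silica and is purified as such. Acid methanolysis (HCl from AcCl in MeOH, 0 °C to rt, Ar) then releases 16 with only volatile by-products.

## Further compounds

F1 | step 5 | 1-bromo-2-iodo-3,4,5-trimethoxybenzene | COc1cc(Br)c(I)c(OC)c1OC
F2 | step 5 | 1-bromo-2-[3,4-dimethoxy-5-(3,4,5-trimethoxyphenoxy)phenoxy]-3,4,5-trimethoxybenzene | COc1cc(Br)c(Oc2cc(OC)c(OC)c(Oc3cc(OC)c(OC)c(OC)c3)c2)c(OC)c1OC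
F3 | step 5 | 1-[2,6-dimethoxy-4-(2,4,6-trimethoxyphenoxy)phenoxy]-2-[3,4-dimethoxy-5-(3,4,5-trimethoxyphenoxy)phenoxy]-3,4,5-trimethoxybenzene | COc1cc(OC)c(Oc2cc(OC)c(Oc3cc(OC)c(OC)c(OC)c3Oc3cc(OC)c(OC)c(Oc4cc(OC)c(OC)c(OC)c4)c3)c(OC)c2)c(OC)c1
F0 | step 1 | none | none
F4 | step 2 | 2-(benzyloxy)-5-bromo-1,3-dimethoxybenzene | COc1cc(Br)cc(OC)c1OCc1ccccc1
F5 | step 2 | 2-[4-(benzyloxy)-3,5-dimethoxyphenoxy]-1,3,5-trimethoxybenzene | COc1cc(OC)c(Oc2cc(OC)c(OCc3ccccc3)c(OC)c2)c(OC)c1
F6 | step 6 | 5-[2,6-diacetoxy-4-(2,4,6-triacetoxyphenoxy)phenoxy]-4-[3,4-diacetoxy-5-(3,4,5-triacetoxyphenoxy)phenoxy]benzene-1,2,3-triyl triacetate | CC(=O)Oc1cc(OC(C)=O)c(Oc2cc(OC(C)=O)c(Oc3cc(OC(C)=O)c(OC(C)=O)c(OC(C)=O)c3Oc3cc(OC(C)=O)c(OC(C)=O)c(Oc4cc(OC(C)=O)c(OC(C)=O)c(OC(C)=O)c4)c3)c(OC(C)=O)c2)c(OC(C)=O)c1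
A1 | alternative 1 | dimethyl 3-oxopentanedioate | COC(=O)CC(=O)CC(=O)OC
A2 | alternative 1 | dimethyl 2-[4-(benzyloxy)-3,5-dimethoxyphenoxy]propanedioate | COC(=O)C(Oc1cc(OC)c(OCc2ccccc2)c(OC)c1)C(=O)OC
A3 | alternative 1 | dimethyl 5-[4-(benzyloxy)-3,5-dimethoxyphenoxy]-2,4,6-trihydroxyisophthalate | COC(=O)c1c(O)c(Oc2cc(OC)c(OCc3ccccc3)c(OC)c2)c(O)c(C(=O)OC)c1O
A4 | alternative 2 | 4-{(Z)-2-[2,6-dimethoxy-4-(2,4,6-trimethoxyphenoxy)phenoxy]ethenyl}-2,3,4-trimethoxycyclobut-2-en-1-one | COC1=C(OC)C(OC)(/C=C\Oc2c(OC)cc(Oc3c(OC)cc(OC)cc3OC)cc2OC)C1=O
A5 | alternative 2 | 6-[2,6-dimethoxy-4-(2,4,6-trimethoxyphenoxy)phenoxy]-2,3,4-trimethoxyphenol | COc1cc(OC)c(Oc2cc(OC)c(Oc3cc(OC)c(OC)c(OC)c3O)c(OC)c2)c(OC)c1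
A6 | alternative 3 | 4-[2-(benzyloxy)-3,4,5-trimethoxyphenoxy]-3-ethoxycyclobut-2-en-1-one | CCOC1=CC(=O)C1Oc1cc(OC)c(OC)c(OC)c1OCc1ccccc1
A7 | alternative 3 | 2-(ethynyloxy)-1,3,5-trimethoxybenzene | C#COc1c(OC)cc(OC)cc1OC
A8 | alternative 3 | 2-[2-(benzyloxy)-3,4,5-trimethoxyphenoxy]-3-ethoxy-5-(2,4,6-trimethoxyphenoxy)phenol | CCOc1cc(Oc2c(OC)cc(OC)cc2OC)cc(O)c1Oc1cc(OC)c(OC)c(OC)c1OCc1ccccc1
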